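## The problem

The target is an ent-labdane: a trans-fused decalin (ring A = C1–C5 and C10, ring B = C5–C10) whose C9 carries a 3-methylenepent-4-enyl chain (C11, C12, C13 with its methylene C16, C14=C15). C17 is the methyl group on C8, C18 the hydroxymethyl and C19 the methyl group on C4, C20 the methyl group on C10; this numbering is kept for every intermediate. Six contiguous stereocentres (4S,5S,6R,8S,9S,10R) must be set: the methyl groups C19, C20 and C17 are axial on one face, while CH2OH, the 6-acetate, the 8-hydroxyl and the C9 chain are equatorial. C4, C8 and C10 are fully substituted and pairwise 1,3-diaxial, so the bonds to them must be made intramolecularly or before the congestion exists. Once the C10 methyl group is in place it closes one face of ring B, so C5 and C6 (syn addition to a 5,6-olefin) and C9 (protonation) can be left to the ring; C4 distinguishes only CH3 from CH2X, cannot steer the other centres reliably, and must be set by a catalyst and relayed through C6. The 2-substituted buta-1,3-diene does not tolerate acid, peracid, halogen or borane and must come last; the tertiary 8-alcohol is β to whatever sits on C9 (elimination, retro-aldol); the 6-acetate lies peri to the free primary 18-hydroxyl, so O6 must be acylated while O18 is still masked and no basic step may follow its release. The feature that opens the synthesis is the sequence C10–C5–C4: if C10 is a carbonyl carbon, ring A is 3-methylcyclohex-2-enone with C19 as its methyl group, C4 as its β-carbon and C5 as its α-carbon, so a hydroxymethyl-anion equivalent (C18) and an aldehyde carbon (C6) can be attached in one flask.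

## Retrosynthesis

The diene is cut at C13–C14: target 29 comes from enol triflate 28 and a vinyl-tin reagent (Stille coupling). A cut at C12–C13 would need a basic butadienyl organometallic, which invites acyl shift from O6 to O18. A final ene–yne metathesis would require an alkyne to survive the oxidative unmasking of C18. Triflate 28 has no diene and is electron-poor, and the forward step only has to be neutral.

The C18–O bond and the acetate are cut next: 28 from silane 27 (Fleming–Tamao oxidation), 27 from alcohol 26 (acetylation). Carrying C18 as a C–Si bond distinguishes the primary from the secondary oxygen without a protecting group. The oxidation must then be run on a substrate without electron-rich unsaturation; the enol triflate qualifies, the diene would not.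

The side chain is cut at C11=C12: triflate 26 from methyl ketone 25 (kinetic enolate), 25 from enone 24 (hydrogenation), 24 from aldehyde 23 (Wittig), 23 from triol 22 (selective oxidation of the primary alcohol). This uses the carbon that ring closure leaves on C9; displacement at C11 would be neopentyl-like.

C5–H and C6–O are cut together: 22 from olefinic ester 20 by hydroboration of C5=C6, with reduction of the ester in the same operation. A 6-ketone would need a dissolving-metal reduction to reach the equatorial alcohol; hydroboration delivers H5 and O6 in one step from the open face.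

C9 is corrected by epimerisation: 20 from its C9 epimer 18. The proton must arrive from the face opposite C20 and C17, which the ring enforces.

Ring B and C10 are cut at C9–C10 in the sense of a retro-[3,3] shift that restores the O6–C6 bond: 18 from lactone 15 through its silyl ketene acetal 16. A cuprate addition to C10 would have to come from the face of the larger C4 substituent. In the lactone the C7–C8 tether forces the cis ring olefin and the C6 stereocentre is transferred to C10. Lactone 15 is monocyclic apart from the lactone and has two stereocentres besides C4.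

C8–C9 is cut in 15: from bromoacetate 14 by an intramolecular Reformatsky reaction, 14 from hydroxy ketone 13. The ester tether lets the C6 oxygen control C8, which an intermolecular acetate addition would not.

C6 is set from a ketone: 13 from ketal 12, 12 from ketone 11 by catalyst-controlled reduction. Resetting C6 makes the relay independent of the aldol diastereoselectivity of the opening step.

C10–C20 and the oxygen shift: 11 from tertiary allylic alcohol 10 (oxidative 1,3-transposition), 10 from enone 9 (methyl addition), 9 from aldol 7 (dehydration). Three routine steps convert the C10 carbonyl into the methyl-bearing olefin carbon and move the oxygen to C6.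

The key cut: 7 is divided at C4–C18 and C5–C6 into enone 5, Grignard reagent 2 and aldehyde 4. No ring is formed, and C4 is made from a commodity enone under catalyst control.

Reagent 2 comes from chloride 1 and magnesium; aldehyde 4 from ester 3 by partial reduction.

## Roads not taken

**Alternative 1:** The C18–O bond would be made late by C–H functionalisation of gem-dimethyl alcohol A1. Its diethyl(hydrido)silyl ether A2 (Et2SiH2, [Ir(cod)OMe]2) would undergo [Rh(cod)Cl]2/bisphosphine-catalysed dehydrogenative silylation of one C18–H bond to give the 6,18-bridged oxasilacycle A3, and Tamao oxidation would give the 6,18-diol.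
- Merits: the equatorial O6 can reach only the equatorial methyl group peri to it, so C4 is desymmetrised by geometry; no silicon is carried through the synthesis; electrophilic Fleming conditions are avoided.
- Weak points: A1 must first be made as a single enantiomer of the ent series, which this plan leaves open. The C17 methyl group is also δ to O6 and is a second possible site. The oxidation frees O6 and O18 together, so the 6-acetate would have to be placed next to the more reactive primary alcohol by protection and deprotection.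
- Comparison: for C18 alone this road is shorter and gentler. The chosen plan sets against it a quaternary centre made with absolute control in the first C–C bond-forming step, and acetylation of O6 while C18 is still a C–Si bond.

**Alternative 2:** C9–C10 and C8–O would be formed in one oxidative dearomatisation: PhI(OAc)2 in a fluorinated alcohol converts phenol acid A4 into a phenoxenium ion, the olefin attacks the para carbon C10, and the acid captures the C8 cation to give dienone lactone A5.
- Merits: C8, C9 and C10 arise in one step from an achiral arene, with the C8 oxygen correctly placed and C11–C13 already attached. This is clearly better than the chosen plan for ring B and the side chain, where about four steps would be saved.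
- Weak points: absolute configuration would depend on a chiral trivalent-iodine reagent, which is unreliable for carbon nucleophiles. Ring A emerges as a cross-conjugated dienone: the C3 carbonyl must be removed, C1=C2 reduced, C4 made quaternary with CH2OH under substrate control only, and C5–H and C6–O added.
- Comparison: the chosen plan spends its steps on ring B but delivers ring A, where the unusual C18 oxygen sits, exactly and enantioselectively.

**Alternative 3:** C5–C10 and C8–C9 would be formed in one intramolecular Diels–Alder reaction of triene A6 (heat or Me2AlCl) to give decalin A7.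
- Merits: both rings and four stereocentres in one step; the C6 oxygen arrives as a silyl enol ether and C11 as an ester. For ring construction this is more economical than the Reformatsky/Claisen pair.
- Weak points: the dienophile is a β,β-disubstituted enoate and the diene terminus C5 is flanked by quaternary C4, so the cycloaddition would be slow. Lewis acid endangers the silyl enol ether, and trans fusion is not assured. A6 already needs the acyclic quaternary C4 stereocentre. A7 has hydrogen at C8, so the tertiary hydroxyl would have to be introduced later at a hindered position.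
- Comparison: the chosen plan takes the C8 oxygen from the aldehyde carbonyl and C4 from a catalytic conjugate addition.

Key step: step 3

Remarks on the chemistry:
- Assumption: the sense of induction of the copper–carbene catalyst for an α-silylalkyl nucleophile is not tabulated; the ligand antipode that gives (4S) is assumed to be identified in a first run (both are available from D- or L-leucinol).
- Ester 3 is taken as the commercial fragrance chemical.
- Compounds 7, 9 and 10 are expected as mixtures (C5/C6 diastereomers, olefin isomers, C10 epimers); the expected major isomer is drawn, and all isomers converge at 11.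

## Route

Step 1
Reactants: 1 (chloromethyl)dimethylphenylsilane
Product: 2 [(dimethylphenylsilyl)methyl]magnesium chloride (solution in Et2O)
Conditions: Mg turnings, BrCH2CH2Br (cat.), Et2O, reflux
Reagents that add atoms: magnesium, [Mg]
Why: Grignard formation by insertion of magnesium into the C–Cl bond; the α-silyl Grignard reagent is a stable, standard hydroxymethyl-anion equivalent.

Step 2
Reactants: 3 ethyl 2-(2-methyl-1,3-dioxolan-2-yl)acetate
Product: 4 2-(2-methyl-1,3-dioxolan-2-yl)acetaldehyde
Conditions: i-Bu2AlH (1.05 equiv), CH2Cl2, −78 °C; aq. potassium sodium tartrate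
Reagents that add atoms: none
Why: Partial reduction of an ester by i-Bu2AlH; the tetrahedral aluminium hemiacetal, held by the neighbouring ketal oxygen, should persist at −78 °C and release the aldehyde only on work-up.

Step 3
Reactants: 5 3-methylcyclohex-2-en-1-one; 2 [(dimethylphenylsilyl)methyl]magnesium chloride; 4 2-(2-methyl-1,3-dioxolan-2-yl)acetaldehyde
Product: 7 (2S,3S)-3-[(dimethylphenylsilyl)methyl]-2-[(1S)-1-hydroxy-2-(2-methyl-1,3-dioxolan-2-yl)ethyl]-3-methylcyclohexan-1-one, via chloromagnesium enolate 6 (not isolated)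
Conditions: Cu(OTf)2 (3 mol%), 1-(1-hydroxy-4-methylpentan-2-yl)-3-(2,4,6-trimethylphenyl)-4,5-dihydro-1H-imidazol-3-ium hexafluorophosphate (4 mol%, one enantiomer, as required for (3S)-6), Et2O, 0 °C, slow addition of 2; then 4, −78 → −40 °C; aq. NH4Cl
Reagents that add atoms: none
Why: Transmetalation of 2 to the carbene-bound copper gives a chiral alkylcopper species that binds the enone as a π-complex, adds oxidatively to the β-carbon C4 (trivalent copper intermediate) and forms C4–C18 by reductive elimination, leaving the regiodefined magnesium enolate 6. The closest known reaction type is the Cu(OTf)2/N-heterocyclic-carbene-catalysed asymmetric conjugate addition of alkyl Grignard reagents to 3-methylcyclohex-2-enone with aldol trapping of the magnesium enolate; the α-silyl Grignard reagent is a new nucleophile in it. No ring is closed. C4 is set by the enantioface selection of the chiral copper–carbene complex. C5 should form trans to the larger silylmethyl group and C6 anti through a closed chair (Zimmerman–Traxler) transition state of the ring-fixed (E)-enolate, but both centres are erased in step 4. The step therefore needs only 1,4- over 1,2-regioselectivity, which copper catalysis and slow addition in Et2O should secure, and enantiofacial selectivity at C4, which rests on the catalyst alone. The enolate reacts only at C5 because it is generated there and trapped at −78 °C before it can equilibrate, and the ketal keeps the second carbonyl of the aldehyde silent.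

Step 4
Reactants: 7 (2S,3S)-3-[(dimethylphenylsilyl)methyl]-2-[(1S)-1-hydroxy-2-(2-methyl-1,3-dioxolan-2-yl)ethyl]-3-methylcyclohexan-1-one
Product: 9 (2Z,3S)-3-[(dimethylphenylsilyl)methyl]-3-methyl-2-[2-(2-methyl-1,3-dioxolan-2-yl)ethylidene]cyclohexan-1-one, via methanesulfonate 8 (not isolated)
Conditions: MeSO2Cl, Et3N, CH2Cl2, 0 °C; then DBU, 23 °C
Reagents that add atoms: none
Why: Aldol dehydration by mesylation and E1cB elimination; all C5/C6 diastereomers converge, and the quaternary C4 prevents the double bond from moving into the ring.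

Step 5
Reactants: 9 (2Z,3S)-3-[(dimethylphenylsilyl)methyl]-3-methyl-2-[2-(2-methyl-1,3-dioxolan-2-yl)ethylidene]cyclohexan-1-one
Product: 10 (2Z,3S)-3-[(dimethylphenylsilyl)methyl]-1,3-dimethyl-2-[2-(2-methyl-1,3-dioxolan-2-yl)ethylidene]cyclohexan-1-ol (both C1 epimers)
Conditions: MeLi, Et2O, −78 °C
Reagents that add atoms: methyllithium, [Li]C
Why: 1,2-Addition of a hard organolithium to the enone carbonyl forms C10–C20; the new carbinol centre is removed in the next step.

Step 6
Reactants: 10 (2Z,3S)-3-[(dimethylphenylsilyl)methyl]-1,3-dimethyl-2-[2-(2-methyl-1,3-dioxolan-2-yl)ethylidene]cyclohexan-1-ol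
Product: 11 1-[(6S)-6-[(dimethylphenylsilyl)methyl]-2,6-dimethylcyclohex-1-en-1-yl]-2-(2-methyl-1,3-dioxolan-2-yl)ethan-1-one
Conditions: pyridinium chlorochromate (2.5 equiv), NaOAc, 4 Å molecular sieves, CH2Cl2, 23 °C
Reagents that add atoms: pyridinium chlorochromate (supplies the carbonyl oxygen), [O-][Cr](=O)(=O)Cl.c1cc[nH+]cc1
Why: Babler–Dauben oxidative transposition: the tertiary allylic chromate ester undergoes a [3,3] shift to C6 and is oxidised to the ketone, placing the olefin at C5=C10; the acetate buffer protects the ketal.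

Step 7
Reactants: 11 1-[(6S)-6-[(dimethylphenylsilyl)methyl]-2,6-dimethylcyclohex-1-en-1-yl]-2-(2-methyl-1,3-dioxolan-2-yl)ethan-1-one
Product: 12 (1R)-1-[(6S)-6-[(dimethylphenylsilyl)methyl]-2,6-dimethylcyclohex-1-en-1-yl]-2-(2-methyl-1,3-dioxolan-2-yl)ethan-1-ol
Conditions: (S)-1-methyl-3,3-diphenyltetrahydro-1H,3H-pyrrolo[1,2-c][1,3,2]oxazaborole [(S)-Me-CBS] (0.5 equiv), BH3·SMe2 (1.0 equiv), PhMe, −30 °C
Reagents that add atoms: none
Why: Corey–Bakshi–Shibata reduction; the fully substituted cyclohexenyl group acts as the large and the CH2 group as the small substituent, so the (S)-catalyst should deliver hydride to give the (6R)-alcohol independently of the remote C4 centre.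

Step 8
Reactants: 12 (1R)-1-[(6S)-6-[(dimethylphenylsilyl)methyl]-2,6-dimethylcyclohex-1-en-1-yl]-2-(2-methyl-1,3-dioxolan-2-yl)ethan-1-ol
Product: 13 (4R)-4-[(6S)-6-[(dimethylphenylsilyl)methyl]-2,6-dimethylcyclohex-1-en-1-yl]-4-hydroxybutan-2-one
Conditions: pyridinium p-toluenesulfonate (0.2 equiv), acetone/H2O (10:1), 40 °C
Reagents that add atoms: water, O
Why: Acid-catalysed ketal hydrolysis (transketalisation to acetone); the weak acid is chosen so that the allylic alcohol is not ionised.

Step 9
Reactants: 13 (4R)-4-[(6S)-6-[(dimethylphenylsilyl)methyl]-2,6-dimethylcyclohex-1-en-1-yl]-4-hydroxybutan-2-one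
Product: 14 (1R)-1-[(6S)-6-[(dimethylphenylsilyl)methyl]-2,6-dimethylcyclohex-1-en-1-yl]-3-oxobutyl bromoacetate
Conditions: BrCH2COBr (1.3 equiv), pyridine (1.5 equiv), CH2Cl2, −20 → 0 °C
Reagents that add atoms: bromoacetyl bromide, BrCC(Br)=O
Why: O-Acylation of a secondary alcohol with an acid bromide; low temperature and the weak base keep the β-acyloxy ketone from eliminating.

Step 10
Reactants: 14 (1R)-1-[(6S)-6-[(dimethylphenylsilyl)methyl]-2,6-dimethylcyclohex-1-en-1-yl]-3-oxobutyl bromoacetate
Product: 15 (4S,6R)-6-[(6S)-6-[(dimethylphenylsilyl)methyl]-2,6-dimethylcyclohex-1-en-1-yl]-4-hydroxy-4-methyloxan-2-one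
Conditions: SmI2 (2.2 equiv), THF, −78 °C
Reagents that add atoms: none
Why: SmI2-promoted intramolecular Reformatsky reaction of a β-bromoacetoxy ketone forms C8–C9; the trivalent samarium enolate binds the ketone oxygen in a bicyclic chair array in which the C6 substituent is equatorial and the new C8–O bond axial, so the C8 methyl group should end cis to the ring-A substituent.

Step 11
Reactants: 15 (4S,6R)-6-[(6S)-6-[(dimethylphenylsilyl)methyl]-2,6-dimethylcyclohex-1-en-1-yl]-4-hydroxy-4-methyloxan-2-one
Product: 18 methyl (4S,8S,9R,10S)-18-(dimethylphenylsilyl)-8-(trimethylsilyloxy)-12,13,14,15,16-pentanorlabd-5-en-11-oate, via bis(trimethylsilyl) ketene acetal 16 (not isolated), via silyloxy acid 17 (not isolated)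
Conditions: LiN(i-Pr)2 (2.5 equiv), Me3SiCl/Et3N (6 equiv), THF, −78 → 23 °C; PhMe, 105 °C; pH 7 buffer; then Me3SiCHN2, PhMe/MeOH, 0 °C
Reagents that add atoms: chlorotrimethylsilane, C[Si](C)(C)Cl; (trimethylsilyl)diazomethane, C[Si](C)(C)C=[N+]=[N-]
Why: Ireland–Claisen rearrangement of a lactone silyl ketene acetal bearing an alkenyl group on the carbinol carbon: the two-atom tether C7–C8 enforces a boat-like transition state, so C9 adds to C10 on the face that O6 leaves and ring B closes with the cis C5=C6 olefin. C6 is thereby transferred to C10 (C20 syn to C19), the C8 methyl group ends syn to C20, and the carboxyl group ends anti to C20 (9-epi), which step 12 corrects. The acid is esterified without isolation.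

Step 12
Reactants: 18 methyl (4S,8S,9R,10S)-18-(dimethylphenylsilyl)-8-(trimethylsilyloxy)-12,13,14,15,16-pentanorlabd-5-en-11-oate
Product: 20 methyl (4S,8S,9S,10S)-18-(dimethylphenylsilyl)-8-(trimethylsilyloxy)-12,13,14,15,16-pentanorlabd-5-en-11-oate, via lithium ester enolate 19 (not isolated)
Conditions: LiN(i-Pr)2 (1.5 equiv), THF, −78 → −30 °C; AcOH, −78 °C
Reagents that add atoms: none
Why: Ester enolisation and kinetic protonation: the face of C9 syn to the axial C20 and C17 methyl groups is blocked, so the proton should enter from the other face and leave the ester equatorial, which is also the more stable epimer; the equatorial silyloxy group is poorly aligned for β-elimination.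

Step 13
Reactants: 20 methyl (4S,8S,9S,10S)-18-(dimethylphenylsilyl)-8-(trimethylsilyloxy)-12,13,14,15,16-pentanorlabd-5-en-11-oate
Product: 22 (4S,5S,6R,8S,9R,10R)-18-(dimethylphenylsilyl)-12,13,14,15,16-pentanorlabdane-6,8,11-triol, via silyl ether diol 21 (not isolated)
Conditions: BH3·SMe2 (8 equiv), THF, 0 → 66 °C; NaOH, H2O2, 0 → 40 °C; then 1 M HCl, THF, 23 °C
Reagents that add atoms: hydrogen peroxide, OO
Why: Hydroboration–oxidation: boron goes to the less substituted C6 and hydrogen to C5, syn, from the face opposite the axial C19, C20 and C17 methyl groups, giving the trans ring fusion and the equatorial 6-alcohol with retention; borane–dimethyl sulfide at reflux also reduces the ester, and the acid wash removes the silyl ether.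

Step 14
Reactants: 22 (4S,5S,6R,8S,9R,10R)-18-(dimethylphenylsilyl)-12,13,14,15,16-pentanorlabdane-6,8,11-triol
Product: 23 (4S,5S,6R,8S,9S,10R)-18-(dimethylphenylsilyl)-6,8-dihydroxy-12,13,14,15,16-pentanorlabdan-11-al
Conditions: TEMPO (2,2,6,6-tetramethylpiperidin-1-oxyl, 0.2 equiv), PhI(OAc)2 (1.2 equiv), CH2Cl2, 23 °C
Reagents that add atoms: none
Why: Oxoammonium-mediated oxidation is selective for the primary alcohol over the hindered secondary and the tertiary alcohol and stops at the aldehyde.

Step 15
Reactants: 23 (4S,5S,6R,8S,9S,10R)-18-(dimethylphenylsilyl)-6,8-dihydroxy-12,13,14,15,16-pentanorlabdan-11-al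
Product: 24 (4S,5S,6R,8S,9S,10R,11E)-18-(dimethylphenylsilyl)-6,8-dihydroxy-14,15-dinorlabd-11-en-13-one
Conditions: Ph3P=CHC(O)CH3 (3 equiv), PhMe, 100 °C
Reagents that add atoms: 1-(triphenylphosphoranylidene)propan-2-one, CC(=O)C=P(c1ccccc1)(c1ccccc1)c1ccccc1
Why: Wittig olefination with a stabilised ylide forms C11=C12 and brings in C12, C13 and C16; the neutral conditions spare the β-hydroxy aldehyde, and the E-olefin is expected.

Step 16
Reactants: 24 (4S,5S,6R,8S,9S,10R,11E)-18-(dimethylphenylsilyl)-6,8-dihydroxy-14,15-dinorlabd-11-en-13-one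
Product: 25 (4S,5S,6R,8S,9S,10R)-18-(dimethylphenylsilyl)-6,8-dihydroxy-14,15-dinorlabdan-13-one
Conditions: H2 (1 atm), Pd/C (10%), EtOAc, 23 °C
Reagents that add atoms: none
Why: Heterogeneous hydrogenation of the conjugated C=C bond; no other olefin is present and the phenylsilane is inert at one atmosphere.

Step 17
Reactants: 25 (4S,5S,6R,8S,9S,10R)-18-(dimethylphenylsilyl)-6,8-dihydroxy-14,15-dinorlabdan-13-one
Product: 26 (4S,5S,6R,8S,9S,10R)-18-(dimethylphenylsilyl)-6,8-dihydroxy-14,15-dinorlabd-13(16)-en-13-yl trifluoromethanesulfonate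
Conditions: KN(SiMe3)2 (3.3 equiv), THF, −78 °C; PhNTf2 (1.2 equiv), −78 → −40 °C
Reagents that add atoms: N-phenylbis(trifluoromethanesulfonimide), O=S(=O)(N(c1ccccc1)S(=O)(=O)C(F)(F)F)C(F)(F)F
Why: Kinetic deprotonation of the methyl ketone at the methyl group and O-sulfonylation of the enolate; the two hindered alkoxides formed from the excess base should not compete for the mild triflating agent.

Step 18
Reactants: 26 (4S,5S,6R,8S,9S,10R)-18-(dimethylphenylsilyl)-6,8-dihydroxy-14,15-dinorlabd-13(16)-en-13-yl trifluoromethanesulfonate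
Product: 27 (4S,5S,6R,8S,9S,10R)-6-acetoxy-18-(dimethylphenylsilyl)-8-hydroxy-14,15-dinorlabd-13(16)-en-13-yl trifluoromethanesulfonate
Conditions: Ac2O (1.5 equiv), pyridine, DMAP (4-(dimethylamino)pyridine, 0.1 equiv), CH2Cl2, 0 → 23 °C
Reagents that add atoms: acetic anhydride, CC(=O)OC(C)=O
Why: Acylation of the secondary alcohol; the tertiary 8-hydroxyl is too hindered to react, and O18 does not yet exist, so no regiochemical question arises.

Step 19
Reactants: 27 (4S,5S,6R,8S,9S,10R)-6-acetoxy-18-(dimethylphenylsilyl)-8-hydroxy-14,15-dinorlabd-13(16)-en-13-yl trifluoromethanesulfonate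
Product: 28 (4S,5S,6R,8S,9S,10R)-6-acetoxy-8,18-dihydroxy-14,15-dinorlabd-13(16)-en-13-yl trifluoromethanesulfonate
Conditions: KBr (1.5 equiv), AcOOH (32% in AcOH), NaOAc, AcOH, 23 °C
Reagents that add atoms: peracetic acid, CC(=O)OO
Why: Fleming–Tamao oxidation: ipso-bromodesilylation removes the phenyl group, and peracid oxidation of the resulting heteroatom-substituted silane moves C18 from silicon to oxygen; the acetate is stable in buffered acetic acid and the electron-poor enol triflate should resist the electrophiles.

Step 20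
Reactants: 28 (4S,5S,6R,8S,9S,10R)-6-acetoxy-8,18-dihydroxy-14,15-dinorlabd-13(16)-en-13-yl trifluoromethanesulfonate
Product: 29 (4S,5S,6R,8S,9S,10R)-8,18-dihydroxylabda-13(16),14-dien-6-yl acetate (the target)
Conditions: Bu3SnCH=CH2 (1.5 equiv), Pd(PPh3)4 (5 mol%), LiCl (3 equiv), THF, 65 °C
Reagents that add atoms: tributyl(vinyl)stannane, C=C[Sn](CCCC)(CCCC)CCCC
Why: Stille coupling of an enol triflate with a vinylstannane (oxidative addition to zerovalent palladium, chloride-assisted transmetalation, reductive elimination) forms C13–C14 under neutral conditions that leave the acetate, both free hydroxyls and the new diene untouched.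

## Compound list

1 | (chloromethyl)dimethylphenylsilane | C[Si](C)(CCl)c1ccccc1 | starting material
2 | [(dimethylphenylsilyl)methyl]magnesium chloride | C[Si](C)(C[Mg]Cl)c1ccccc1 | intermediate
3 | ethyl 2-(2-methyl-1,3-dioxolan-2-yl)acetate | CCOC(=O)CC1(C)OCCO1 | starting material
4 | 2-(2-methyl-1,3-dioxolan-2-yl)acetaldehyde | CC1(CC=O)OCCO1 | intermediate
5 | 3-methylcyclohex-2-en-1-one | CC1=CC(=O)CCC1 | starting material
6 | chloromagnesium (3S)-3-[(dimethylphenylsilyl)methyl]-3-methylcyclohex-1-en-1-olate | C[C@]1(C[Si](C)(C)c2ccccc2)CCCC(O[Mg]Cl)=C1 | intermediate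
7 | (2S,3S)-3-[(dimethylphenylsilyl)methyl]-2-[(1S)-1-hydroxy-2-(2-methyl-1,3-dioxolan-2-yl)ethyl]-3-methylcyclohexan-1-one | O=C1CCC[C@](C)(C[Si](C)(C)c2ccccc2)[C@H]1[C@@H](O)CC1(C)OCCO1 | intermediate
8 | (1S)-1-[(1S,2S)-2-[(dimethylphenylsilyl)methyl]-2-methyl-6-oxocyclohexyl]-2-(2-methyl-1,3-dioxolan-2-yl)ethyl methanesulfonate | O=C1CCC[C@](C)(C[Si](C)(C)c2ccccc2)[C@H]1[C@@H](OS(C)(=O)=O)CC1(C)OCCO1 | intermediate
9 | (2Z,3S)-3-[(dimethylphenylsilyl)methyl]-3-methyl-2-[2-(2-methyl-1,3-dioxolan-2-yl)ethylidene]cyclohexan-1-one | O=C1CCC[C@](C)(C[Si](C)(C)c2ccccc2)/C1=C/CC1(C)OCCO1 | intermediate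
10 | (2Z,3S)-3-[(dimethylphenylsilyl)methyl]-1,3-dimethyl-2-[2-(2-methyl-1,3-dioxolan-2-yl)ethylidene]cyclohexan-1-ol (C1 epimers, centre left open) | CC1(C/C=C2\C(C)(O)CCC[C@]2(C)C[Si](C)(C)c2ccccc2)OCCO1 | intermediate
11 | 1-[(6S)-6-[(dimethylphenylsilyl)methyl]-2,6-dimethylcyclohex-1-en-1-yl]-2-(2-methyl-1,3-dioxolan-2-yl)ethan-1-one | CC1(CC(=O)C2=C(C)CCC[C@]2(C)C[Si](C)(C)c2ccccc2)OCCO1 | intermediate
12 | (1R)-1-[(6S)-6-[(dimethylphenylsilyl)methyl]-2,6-dimethylcyclohex-1-en-1-yl]-2-(2-methyl-1,3-dioxolan-2-yl)ethan-1-ol | CC1(C[C@@H](O)C2=C(C)CCC[C@]2(C)C[Si](C)(C)c2ccccc2)OCCO1 | intermediate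
13 | (4R)-4-[(6S)-6-[(dimethylphenylsilyl)methyl]-2,6-dimethylcyclohex-1-en-1-yl]-4-hydroxybutan-2-one | CC(=O)C[C@@H](O)C1=C(C)CCC[C@]1(C)C[Si](C)(C)c1ccccc1 | intermediate
14 | (1R)-1-[(6S)-6-[(dimethylphenylsilyl)methyl]-2,6-dimethylcyclohex-1-en-1-yl]-3-oxobutyl bromoacetate | CC(=O)C[C@@H](OC(=O)CBr)C1=C(C)CCC[C@]1(C)C[Si](C)(C)c1ccccc1 | intermediate
15 | (4S,6R)-6-[(6S)-6-[(dimethylphenylsilyl)methyl]-2,6-dimethylcyclohex-1-en-1-yl]-4-hydroxy-4-methyloxan-2-one | C[C@]1(O)C[C@@H](OC(=O)C1)C1=C(C)CCC[C@]1(C)C[Si](C)(C)c1ccccc1 | intermediate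
16 | (2R,4S)-2-[(6S)-6-[(dimethylphenylsilyl)methyl]-2,6-dimethylcyclohex-1-en-1-yl]-4-methyl-4,6-bis(trimethylsilyloxy)-3,4-dihydro-2H-pyran | C[C@]1(O[Si](C)(C)C)C[C@@H](OC(O[Si](C)(C)C)=C1)C1=C(C)CCC[C@]1(C)C[Si](C)(C)c1ccccc1 | intermediate
17 | (4S,8S,9R,10S)-18-(dimethylphenylsilyl)-8-(trimethylsilyloxy)-12,13,14,15,16-pentanorlabd-5-en-11-oic acid | OC(=O)[C@@H]1[C@]2(C)CCC[C@](C)(C[Si](C)(C)c3ccccc3)C2=CC[C@]1(C)O[Si](C)(C)C | intermediate
18 | methyl (4S,8S,9R,10S)-18-(dimethylphenylsilyl)-8-(trimethylsilyloxy)-12,13,14,15,16-pentanorlabd-5-en-11-oate | COC(=O)[C@@H]1[C@]2(C)CCC[C@](C)(C[Si](C)(C)c3ccccc3)C2=CC[C@]1(C)O[Si](C)(C)C | intermediate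
19 | lithium enolate of 18 (C9=C11, O-lithiated) | COC(O[Li])=C1[C@]2(C)CCC[C@](C)(C[Si](C)(C)c3ccccc3)C2=CC[C@]1(C)O[Si](C)(C)C | intermediate
20 | methyl (4S,8S,9S,10S)-18-(dimethylphenylsilyl)-8-(trimethylsilyloxy)-12,13,14,15,16-pentanorlabd-5-en-11-oate | COC(=O)[C@H]1[C@]2(C)CCC[C@](C)(C[Si](C)(C)c3ccccc3)C2=CC[C@]1(C)O[Si](C)(C)C | intermediate
21 | (4S,5S,6R,8S,9R,10R)-18-(dimethylphenylsilyl)-8-(trimethylsilyloxy)-12,13,14,15,16-pentanorlabdane-6,11-diol | OC[C@H]1[C@]2(C)CCC[C@](C)(C[Si](C)(C)c3ccccc3)[C@H]2[C@H](O)C[C@]1(C)O[Si](C)(C)C | intermediate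
22 | (4S,5S,6R,8S,9R,10R)-18-(dimethylphenylsilyl)-12,13,14,15,16-pentanorlabdane-6,8,11-triol | OC[C@H]1[C@]2(C)CCC[C@](C)(C[Si](C)(C)c3ccccc3)[C@H]2[C@H](O)C[C@]1(C)O | intermediate
23 | (4S,5S,6R,8S,9S,10R)-18-(dimethylphenylsilyl)-6,8-dihydroxy-12,13,14,15,16-pentanorlabdan-11-al | O=C[C@H]1[C@]2(C)CCC[C@](C)(C[Si](C)(C)c3ccccc3)[C@H]2[C@H](O)C[C@]1(C)O | intermediate
24 | (4S,5S,6R,8S,9S,10R,11E)-18-(dimethylphenylsilyl)-6,8-dihydroxy-14,15-dinorlabd-11-en-13-one | CC(=O)/C=C/[C@H]1[C@]2(C)CCC[C@](C)(C[Si](C)(C)c3ccccc3)[C@H]2[C@H](O)C[C@]1(C)O | intermediate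
25 | (4S,5S,6R,8S,9S,10R)-18-(dimethylphenylsilyl)-6,8-dihydroxy-14,15-dinorlabdan-13-one | CC(=O)CC[C@H]1[C@]2(C)CCC[C@](C)(C[Si](C)(C)c3ccccc3)[C@H]2[C@H](O)C[C@]1(C)O | intermediate
26 | (4S,5S,6R,8S,9S,10R)-18-(dimethylphenylsilyl)-6,8-dihydroxy-14,15-dinorlabd-13(16)-en-13-yl trifluoromethanesulfonate | C=C(OS(=O)(=O)C(F)(F)F)CC[C@H]1[C@]2(C)CCC[C@](C)(C[Si](C)(C)c3ccccc3)[C@H]2[C@H](O)C[C@]1(C)O | intermediate
27 | (4S,5S,6R,8S,9S,10R)-6-acetoxy-18-(dimethylphenylsilyl)-8-hydroxy-14,15-dinorlabd-13(16)-en-13-yl trifluoromethanesulfonate | C=C(OS(=O)(=O)C(F)(F)F)CC[C@H]1[C@]2(C)CCC[C@](C)(C[Si](C)(C)c3ccccc3)[C@H]2[C@H](OC(C)=O)C[C@]1(C)O | intermediate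
28 | (4S,5S,6R,8S,9S,10R)-6-acetoxy-8,18-dihydroxy-14,15-dinorlabd-13(16)-en-13-yl trifluoromethanesulfonate | C=C(OS(=O)(=O)C(F)(F)F)CC[C@H]1[C@]2(C)CCC[C@](C)(CO)[C@H]2[C@H](OC(C)=O)C[C@]1(C)O | intermediate
29 | (4S,5S,6R,8S,9S,10R)-8,18-dihydroxylabda-13(16),14-dien-6-yl acetate | C=CC(=C)CC[C@H]1[C@]2(C)CCC[C@](C)(CO)[C@H]2[C@H](OC(C)=O)C[C@]1(C)O | target

## Step count and risks

Total step count: 20. Longest linear sequence: 19 steps (from 3 through steps 2–20; the branch from 1 through steps 1 and 3–20 is equally long).

Least certain steps: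

**Step 3 (key step).** The silicon-stabilised alkyl group may transfer from copper too slowly, so that uncatalysed 1,2-addition and a less selective background pathway erode conversion and enantiofacial selectivity; the magnesium enolate may also deprotonate the enolisable aldehyde instead of adding to it. Fallback, exchanging the roles of the two C4 substituents: starting from 2, addition to 3-ethoxycyclohex-2-en-1-one and acidic work-up would give 3-[(dimethylphenylsilyl)methyl]cyclohex-2-en-1-one F1. Addition of MeMgBr to F1 with the same Cu(OTf)2/carbene system (ligand antipode as required) would form the same C4 enolate as its bromomagnesium salt, which is trapped with 4 to come back at 7.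

**Step 11.** The boat-like transition state must bring the fully substituted olefin carbon C10 onto C9 while the C8 methyl group is pushed toward C20; if the barrier is too high, thermal ionisation of the allylic C6–O bond with elimination, or decay of the ketene acetal, may take over.

**Step 12.** Deprotonation of the crowded C9–H may be slow, and at the temperature then needed β-elimination of the C8 silyloxy group toward the conjugated 8,9-olefin may compete. Fallback, setting out from 18: the 9-epi centre is carried on. The conditions of step 13 would give (4S,5S,6R,8S,9S,10R)-18-(dimethylphenylsilyl)-12,13,14,15,16-pentanorlabdane-6,8,11-triol F2, and TEMPO/PhI(OAc)2 would give (4S,5S,6R,8S,9R,10R)-18-(dimethylphenylsilyl)-6,8-dihydroxy-12,13,14,15,16-pentanorlabdan-11-al F3. Its far more acidic α-hydrogen allows equilibration with DBU to the equatorial aldehyde, coming back at 23.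

**Step 7.** The acyl group is twisted out of conjugation and flanked by a quaternary carbon, so binding to the oxazaborolidine may be hindered and uncatalysed borane reduction may lower the facial selectivity. Fallback, setting out from 11: Luche reduction (NaBH4, CeCl3·7H2O) would give 12 together with (1S)-1-[(6S)-6-[(dimethylphenylsilyl)methyl]-2,6-dimethylcyclohex-1-en-1-yl]-2-(2-methyl-1,3-dioxolan-2-yl)ethan-1-ol F4. The two are diastereomers because of C4 and would be separated by chromatography; F4 is returned to 11 with Dess–Martin periodinane and recycled, and the route is rejoined at 12.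

**Step 19.** Electrophilic bromine or peracid may attack the enol triflate, and acid-promoted shift of the acetyl group from O6 to the newly freed O18 may set in during the long exposure. Fallback, setting out from 26:
- Stille coupling first would give (4S,5S,6R,8S,9S,10R)-18-(dimethylphenylsilyl)labda-13(16),14-diene-6,8-diol F5;
- oxidation of the phenylsilane under basic, olefin-tolerant conditions (KH, t-BuOOH, DMF; then Bu4NF) would give (4S,5S,6R,8S,9S,10R)-labda-13(16),14-diene-6,8,18-triol F6;
- silylation of the primary hydroxyl (t-BuMe2SiCl, imidazole) would give (4S,5S,6R,8S,9S,10R)-18-(tert-butyldimethylsilyloxy)labda-13(16),14-diene-6,8-diol F7;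
- acetylation would give (4S,5S,6R,8S,9S,10R)-18-(tert-butyldimethylsilyloxy)-8-hydroxylabda-13(16),14-dien-6-yl acetate F8;
- HF·pyridine removes the silyl ether and comes back at 29.

## Further compounds

F1 | step 3 | 3-[(dimethylphenylsilyl)methyl]cyclohex-2-en-1-one | O=C1C=C(C[Si](C)(C)c2ccccc2)CCC1
F2 | step 12 | (4S,5S,6R,8S,9S,10R)-18-(dimethylphenylsilyl)-12,13,14,15,16-pentanorlabdane-6,8,11-triol (9-epimer of 22) | OC[C@@H]1[C@]2(C)CCC[C@](C)(C[Si](C)(C)c3ccccc3)[C@H]2[C@H](O)C[C@]1(C)O
F3 | step 12 | (4S,5S,6R,8S,9R,10R)-18-(dimethylphenylsilyl)-6,8-dihydroxy-12,13,14,15,16-pentanorlabdan-11-al (9-epimer of 23) | O=C[C@@H]1[C@]2(C)CCC[C@](C)(C[Si](C)(C)c3ccccc3)[C@H]2[C@H](O)C[C@]1(C)O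
F4 | step 7 | (1S)-1-[(6S)-6-[(dimethylphenylsilyl)methyl]-2,6-dimethylcyclohex-1-en-1-yl]-2-(2-methyl-1,3-dioxolan-2-yl)ethan-1-ol | CC1(C[C@H](O)C2=C(C)CCC[C@]2(C)C[Si](C)(C)c2ccccc2)OCCO1
F5 | step 19 | (4S,5S,6R,8S,9S,10R)-18-(dimethylphenylsilyl)labda-13(16),14-diene-6,8-diol | C=CC(=C)CC[C@H]1[C@]2(C)CCC[C@](C)(C[Si](C)(C)c3ccccc3)[C@H]2[C@H](O)C[C@]1(C)O
F6 | step 19 | (4S,5S,6R,8S,9S,10R)-labda-13(16),14-diene-6,8,18-triol | C=CC(=C)CC[C@H]1[C@]2(C)CCC[C@](C)(CO)[C@H]2[C@H](O)C[C@]1(C)O
F7 | step 19 | (4S,5S,6R,8S,9S,10R)-18-(tert-butyldimethylsilyloxy)labda-13(16),14-diene-6,8-diol | C=CC(=C)CC[C@H]1[C@]2(C)CCC[C@](C)(CO[Si](C)(C)C(C)(C)C)[C@H]2[C@H](O)C[C@]1(C)O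
F8 | step 19 | (4S,5S,6R,8S,9S,10R)-18-(tert-butyldimethylsilyloxy)-8-hydroxylabda-13(16),14-dien-6-yl acetate | C=CC(=C)CC[C@H]1[C@]2(C)CCC[C@](C)(CO[Si](C)(C)C(C)(C)C)[C@H]2[C@H](OC(C)=O)C[C@]1(C)O
A1 | alternative 1 | gem-dimethyl C6 alcohol (12-O-tert-butyldimethylsilyl, 8-O-methoxymethyl) | CC(C)(C)[Si](C)(C)OCC[C@H]1[C@]2(C)CCCC(C)(C)[C@H]2[C@H](O)C[C@]1(C)OCOC
A2 | alternative 1 | diethyl(hydrido)silyl ether of A1 | CC(C)(C)[Si](C)(C)OCC[C@H]1[C@]2(C)CCCC(C)(C)[C@H]2[C@H](O[SiH](CC)CC)C[C@]1(C)OCOC
A3 | alternative 1 | 6,18-bridged diethyl oxasilacycle | CC(C)(C)[Si](C)(C)OCC[C@H]1[C@]2(C)CCC[C@](C)(C[Si]3(CC)CC)[C@H]2[C@H](O3)C[C@]1(C)OCOC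
A4 | alternative 2 | (4E)-7-(3-hydroxy-2,6-dimethylphenyl)-5-methylhept-4-enoic acid | Cc1ccc(O)c(C)c1CC/C(C)=C/CCC(=O)O
A5 | alternative 2 | tricyclic cross-conjugated dienone δ-lactone | O=C1CC[C@H]2[C@]3(C)C=CC(=O)C(C)=C3CC[C@]2(C)O1
A6 | alternative 3 | acyclic silyloxydiene enoate | COC(=O)/C=C(\C)CCC[C@](C)(CO[Si](C(C)C)(C(C)C)C(C)C)/C=C(O[Si](C)(C)C(C)(C)C)/C=C/C
A7 | alternative 3 | trans-decalin silyl enol ether with C9 ester | COC(=O)[C@H]1[C@]2(C)CCC[C@](C)(CO[Si](C(C)C)(C(C)C)C(C)C)[C@H]2C(O[Si](C)(C)C(C)(C)C)=C[C@H]1C
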